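**Plan**

1. Numbering: decalin C1–C10 (rings A, B); ring C = C8, C9, C11–C14; oxocene = O–C13–C14–C15–C16–C17(CH3)=C18H–C19H2–O. Enabling feature: the ring oxygen sits on C19, next to the C17=C18 olefin (an allylic ether), so C19 can be an oxocarbenium carbon and C18 a carbene-derived carbon.
2. Cuts, oxocene: delete C18 (bonds C17–C18 and C18–C19) to reach the seven-membered cyclic enol ether O–C19H=C17(CH3) (oxepine ring O, C13, C14, C15, C16, C17, C19) through its dibromocyclopropane; then cut C19=C17 (Wittig) and O–C19 (acetal) to reach a 13-hydroxy 17-ketone.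
3. Cuts, core: C13–O and C8–C14 (cation–olefin cyclization) lead to a bicyclic (13E)-dienone with an exocyclic C8 methylene; C14–C15 (Suzuki) and C13–CH3 (carboalumination) lead to the alkyne made from the methyl ketone of (+)-larixol.
4. Forward: rings A and B come from larixol; ring C and a pyran close together in acid; the pyran is opened, re-closed one atom larger as the oxepine, and this is expanded to the oxocene.
5. Stereochemistry: C5, C6, C9, C10 from larixol; the 13E olefin from syn carboalumination; C8, C13, C14 from chair-like anti addition across that olefin; the ring-cis olefin from the disrotatory cyclopropane opening, into which both cyclopropane diastereomers converge.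

Key step: step 10

Assumption: (+)-larixol [(13S)-labda-8(17),14-diene-6α,13-diol] and 2-methyl-2-vinyl-1,3-dioxolane are taken as purchasable.

**Route**

Step 1
Reactants: 1 (+)-larixol
Product: 2 6α-hydroxy-14,15-dinorlabd-8(17)-en-13-one (C9 side chain CH2CH2COCH3)
Conditions: KMnO4, MgSO4, acetone–H2O, 0 °C
Reagents that add atoms: none
Why: Permanganate should attack the unhindered vinyl group faster than the shielded exocyclic C8 methylene, and the oxidized tertiary carbinol undergoes glycol-type C13–C14 cleavage to the methyl ketone (oxidative degradation of a tertiary vinyl carbinol), leaving C5, C6, C9 and C10 untouched.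

Step 2
Reactants: 2 6α-hydroxy-14,15-dinorlabd-8(17)-en-13-one
Product: 3 6α-(tert-butyldimethylsilyloxy)-14,15-dinorlabd-8(17)-en-13-one
Conditions: TBSOTf, 2,6-lutidine, CH2Cl2, −78 to 0 °C
Reagents that add atoms: tert-butyldimethylsilyl triflate, CC(C)(C)[Si](C)(C)OS(=O)(=O)C(F)(F)F
Why: Silyl triflate silylation of the only hydroxyl (hindered equatorial 6α-OH) under weakly basic conditions that should not enolize the ketone; the ether is chosen to survive the later base, carbene, organometallic and Lewis-acid steps.

Step 3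
Reactants: 3 6α-(tert-butyldimethylsilyloxy)-14,15-dinorlabd-8(17)-en-13-one
Product: 5 terminal alkyne (C9 side chain CH2CH2C≡CH; 6α-OTBS; exocyclic C8 methylene), via enol phosphate 4 (not isolated)
Conditions: LDA (1.1 equiv), THF, −78 °C; ClP(O)(OEt)2; then LDA (2.3 equiv), −78 °C to rt; H2O
Reagents that add atoms: none
Why: Kinetic deprotonation at the methyl group, O-phosphorylation and base-induced elimination of the enol phosphate (one-pot methyl ketone to terminal alkyne conversion) should give the alkyne without touching the exocyclic olefin.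

Step 4
Reactants: 5 terminal alkyne
Product: 7 (E)-vinyl iodide (C9 side chain CH2CH2C(CH3)=CHI), via alkenylalane 6 (not isolated)
Conditions: Me3Al (3 equiv), Cp2ZrCl2 (0.3 equiv), CH2Cl2, 0 °C to rt; then I2, THF, −30 °C
Reagents that add atoms: trimethylaluminium, C[Al](C)C; iodine, II
Why: Zirconium-catalysed Negishi carboalumination adds CH3 and Al syn across the alkyne, methyl on the internal carbon, and iodinolysis with retention gives the (E)-trisubstituted vinyl iodide, fixing the olefin geometry that later encodes the C13/C14 relationship.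

Step 5
Reactants: 7 (E)-vinyl iodide; 8 2-methyl-2-vinyl-1,3-dioxolane
Product: 11 (13E)-dienone (C9 side chain CH2CH2C(CH3)=CHCH2CH2COCH3; 6α-OTBS; exocyclic C8 methylene), via B-alkyl-9-BBN 9 (not isolated), via dioxolane-protected dienone 10 (not isolated)
Conditions: 8, 9-BBN-H, THF, rt; then 7, PdCl2(dppf) (5 mol %), AsPh3, Cs2CO3, DMF–H2O, rt; then 1 M HCl, THF, rt
Reagents that add atoms: water, O
Why: B-alkyl Suzuki–Miyaura coupling of the anti-Markovnikov hydroboration product of 8 proceeds with retention of olefin geometry and brings in C15–C17 plus the C17 methyl; dilute acid then unmasks the methyl ketone (ketal hydrolysis) without harming the hindered silyl ether.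

Step 6
Reactants: 11 (13E)-dienone
Product: 13 tricyclic hydroxy ketone (13α-OH; 13β-CH3; 14β-CH2CH2COCH3; 8β-CH3; 6α-OTBS), via tetracyclic enol ether 12 (not isolated)
Conditions: CF3CO2H·SnCl4 (2.5 equiv), CH2Cl2, −78 °C; then 1 M HCl, THF–H2O, rt
Reagents that add atoms: water, O
Why: Protonation of the exocyclic C8 methylene gives the tertiary C8 cation, which the 13E olefin attacks through a chair transition state while the ketone oxygen adds anti at C13 (cation–olefin cyclization terminated by a ketone oxygen, the reaction type that turns farnesylacetone into its tricyclic enol ether), so C8 (β-methyl), C14 (β chain, α-H) and C13 (α-oxygen, β-methyl) follow from the decalin and the E geometry; aqueous acid then hydrates the enol ether to the hydroxy ketone.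

Step 7
Reactants: 13 tricyclic hydroxy ketone
Product: 14 methyl enol ether (14β-CH2CH2C(CH3)=CHOCH3, E/Z mixture; 13α-OH)
Conditions: MeOCH2PPh3Cl, NaHMDS (3.5 equiv each), THF, 0 to 40 °C
Reagents that add atoms: (methoxymethyl)triphenylphosphonium chloride, COC[P+](c1ccccc1)(c1ccccc1)c1ccccc1.[Cl-]
Why: Wittig methoxymethylenation of the unhindered methyl ketone (excess ylide, because the tertiary alkoxide forms first) installs C19 at the aldehyde oxidation level; the enol ether geometry is irrelevant.

Step 8
Reactants: 14 methyl enol ether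
Product: 16 seven-membered cyclic enol ether (oxepine O–C19H=C17(CH3)–C16–C15–C14–C13 trans-fused to ring C; 6α-OTBS), via cyclic methyl acetal 15 (not isolated)
Conditions: PPTS (0.1 equiv), CH2Cl2, rt; then pyridine, PhCl, 135 °C
Reagents that add atoms: none
Why: Acid-catalysed intramolecular addition of the tertiary 13-OH to the protonated enol ether should close the trans-fused oxepane as a mixed methyl acetal (helped by the gauche, diequatorial O-13 and C14 chain), and buffered thermal loss of methanol (acetal to enol ether elimination) can place the double bond only at C19=C17; the transient acetal stereocentres vanish again.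

Step 9
Reactants: 16 seven-membered cyclic enol ether
Product: 17 dibromocyclopropane (2-oxabicyclo[5.1.0]octane: CBr2 bridging C19 and C17; both cis-fused diastereomers)
Conditions: CHBr3, KOtBu, pentane, −20 to 0 °C
Reagents that add atoms: bromoform, BrC(Br)Br
Why: [2+1] cycloaddition of dibromocarbene to the electron-rich trisubstituted enol ether, the only nucleophilic olefin present; the facial mixture at C17/C19 is of no consequence because both centres lose their stereogenicity in steps 10 and 11.

Step 10
Reactants: 17 dibromocyclopropane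
Product: 18 eight-membered allylic acetal acetate (O–C19H(OAc)–C18(Br)=C17(CH3)–C16, ring-cis olefin; C19 epimers; 6α-OTBS)
Conditions: AgOAc, NaOAc, toluene, 80 °C, dark
Reagents that add atoms: silver acetate, CC(=O)[O-].[Ag+]
Why: Silver-assisted loss from C18 of the bromide that is cis to the oxepane ring atoms is concerted with disrotatory two-electron electrocyclic opening of the cyclopropane (Woodward–Hoffmann–DePuy rule), which cleaves the C17–C19 bond shared by the three- and seven-membered rings with a push from the ring oxygen and gives an eight-membered 2-bromoallyl cation, that is an α,β-unsaturated oxocarbenium ion, which acetate captures at C19. The closest known reaction type is the silver- or base-promoted ring expansion of gem-dihalocyclopropanated cyclic enol ethers (cyclopropanated glycals to 2-bromo-oxepines), here one ring size up. No new ring is closed: the oxepane O, C13, C14, C15, C16, C17, C19 becomes the oxocene by insertion of C18 between C17 and C19 when the zero-atom bridge of the bicyclo[5.1.0] system opens. The only new stereocentre, acetal carbon C19, forms unselectively and is erased in step 11, while the ring olefin can only be cis (C16 and C19 on the same side) because the ring atoms rotate inward. The step needs ionization of the right bromide and capture at C19 rather than C17: only the endo bromide is stereoelectronically allowed to leave (the other remains as vinyl bromide), the charge sits on the oxygen-bearing C19, and C17 is fully substituted. Both cyclopropane diastereomers converge on the same cation, and the acetate buffer should keep the silyl ether and the tertiary C13–O bond intact.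

Step 11
Reactants: 18 eight-membered allylic acetal acetate
Product: 19 bromo-oxocene (O–C19H2–C18(Br)=C17(CH3)–C16; 6α-OTBS)
Conditions: Et3SiH, BF3·OEt2, CH2Cl2, −78 °C
Reagents that add atoms: none
Why: Lewis-acid ionization of the acetate regenerates the conjugated oxocarbenium ion and triethylsilane should deliver hydride to the unhindered, charge-bearing C19 and not to the fully substituted C17 (ionic hydrogenation of an acetal), which removes the C19 stereocentre.

Step 12
Reactants: 19 bromo-oxocene
Product: 20 silyl ether of the target (O–C19H2–C18H=C17(CH3)–C16, ring-cis (Z) olefin; 6α-OTBS)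
Conditions: Bu3SnH, AIBN (cat.), toluene, 100 °C
Reagents that add atoms: none
Why: Radical chain hydrodebromination of the vinyl bromide with a stannane; the ring holds the olefin geometry, and the non-basic radical conditions avoid the β-alkoxide elimination open to a 2-metallated allyl ether.

Step 13
Reactants: 20 silyl ether of the target
Product: 21 target (CNP0179324.1)
Conditions: TBAF, THF, 60 °C
Reagents that add atoms: none
Why: Fluoride-mediated desilylation frees the 6α-hydroxyl without touching the allylic ether or the olefin.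

**Compound list**

1 | (+)-larixol, (13S)-labda-8(17),14-diene-6α,13-diol | C=C[C@@](C)(O)CC[C@H]1C(=C)C[C@H](O)[C@H]2C(C)(C)CCC[C@]12C | starting material
2 | 6α-hydroxy-14,15-dinorlabd-8(17)-en-13-one | CC(=O)CC[C@H]1C(=C)C[C@H](O)[C@H]2C(C)(C)CCC[C@]12C | intermediate
3 | 6α-(tert-butyldimethylsilyloxy)-14,15-dinorlabd-8(17)-en-13-one | CC(=O)CC[C@H]1C(=C)C[C@H](O[Si](C)(C)C(C)(C)C)[C@H]2C(C)(C)CCC[C@]12C | intermediate
4 | diethyl enol phosphate of 3 (terminal enol, from the methyl group) | C=C(OP(=O)(OCC)OCC)CC[C@H]1C(=C)C[C@H](O[Si](C)(C)C(C)(C)C)[C@H]2C(C)(C)CCC[C@]12C | intermediate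
5 | terminal alkyne, C9 side chain CH2CH2C≡CH, 6α-OTBS | C#CCC[C@H]1C(=C)C[C@H](O[Si](C)(C)C(C)(C)C)[C@H]2C(C)(C)CCC[C@]12C | intermediate
6 | (E)-alkenyldimethylalane, side chain CH2CH2C(CH3)=CH–AlMe2 | C[Al](C)/C=C(\C)CC[C@H]1C(=C)C[C@H](O[Si](C)(C)C(C)(C)C)[C@H]2C(C)(C)CCC[C@]12C | intermediate
7 | (E)-vinyl iodide, side chain CH2CH2C(CH3)=CHI | I/C=C(\C)CC[C@H]1C(=C)C[C@H](O[Si](C)(C)C(C)(C)C)[C@H]2C(C)(C)CCC[C@]12C | intermediate
8 | 2-methyl-2-vinyl-1,3-dioxolane | C=CC1(C)OCCO1 | starting material
9 | B-[2-(2-methyl-1,3-dioxolan-2-yl)ethyl]-9-borabicyclo[3.3.1]nonane | CC1(CCB2C3CCCC2CCC3)OCCO1 | intermediate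
10 | ethylene ketal of the (13E)-dienone | CC1(CC/C=C(\C)CC[C@H]2C(=C)C[C@H](O[Si](C)(C)C(C)(C)C)[C@H]3C(C)(C)CCC[C@]23C)OCCO1 | intermediate
11 | (13E)-dienone, side chain CH2CH2C(CH3)=CHCH2CH2COCH3, 6α-OTBS, exocyclic C8 methylene | CC(=O)CC/C=C(\C)CC[C@H]1C(=C)C[C@H](O[Si](C)(C)C(C)(C)C)[C@H]2C(C)(C)CCC[C@]12C | intermediate
12 | tetracyclic enol ether (pyran O–C13 … C16=C17(CH3)–O, trans-fused to ring C) | O1[C@@]2(C)CC[C@@H]3[C@@]4(C)CCCC(C)(C)[C@@H]4[C@@H](O[Si](C)(C)C(C)(C)C)C[C@@]3(C)[C@@H]2CC=C1C | intermediate
13 | tricyclic hydroxy ketone: 13α-OH, 13β-CH3, 14β-(3-oxobutyl), 8β-CH3, 6α-OTBS | O[C@@]1(C)CC[C@@H]2[C@@]3(C)CCCC(C)(C)[C@@H]3[C@@H](O[Si](C)(C)C(C)(C)C)C[C@@]2(C)[C@@H]1CCC(C)=O | intermediate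
14 | methyl enol ether, 14β-CH2CH2C(CH3)=CHOCH3 (E/Z), 13α-OH | O[C@@]1(C)CC[C@@H]2[C@@]3(C)CCCC(C)(C)[C@@H]3[C@@H](O[Si](C)(C)C(C)(C)C)C[C@@]2(C)[C@@H]1CCC(C)=COC | intermediate
15 | cyclic methyl acetal (2-methoxy-3-methyloxepane fused at C13/C14, epimers at C17 and C19) | COC1O[C@@]2(C)CC[C@@H]3[C@@]4(C)CCCC(C)(C)[C@@H]4[C@@H](O[Si](C)(C)C(C)(C)C)C[C@@]3(C)[C@@H]2CCC1C | intermediate
16 | seven-membered cyclic enol ether, O–C19H=C17(CH3), trans-fused to ring C | CC1=CO[C@@]2(C)CC[C@@H]3[C@@]4(C)CCCC(C)(C)[C@@H]4[C@@H](O[Si](C)(C)C(C)(C)C)C[C@@]3(C)[C@@H]2CC1 | intermediate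
17 | dibromocyclopropane, CBr2 (C18) bridging C19 and C17, both cis-fused diastereomers | BrC1(Br)C2O[C@@]3(C)CC[C@@H]4[C@@]5(C)CCCC(C)(C)[C@@H]5[C@@H](O[Si](C)(C)C(C)(C)C)C[C@@]4(C)[C@@H]3CCC12C | intermediate
18 | eight-membered allylic acetal acetate, C19–OAc (epimers), C18–Br, ring-cis olefin | C/C1=C(Br)/C(OC(C)=O)O[C@@]2(C)CC[C@@H]3[C@@]4(C)CCCC(C)(C)[C@@H]4[C@@H](O[Si](C)(C)C(C)(C)C)C[C@@]3(C)[C@@H]2CC1 | intermediate
19 | bromo-oxocene, C18–Br, ring-cis olefin, 6α-OTBS | C/C1=C(Br)/CO[C@@]2(C)CC[C@@H]3[C@@]4(C)CCCC(C)(C)[C@@H]4[C@@H](O[Si](C)(C)C(C)(C)C)C[C@@]3(C)[C@@H]2CC1 | intermediate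
20 | 6-O-tert-butyldimethylsilyl ether of the target | C/C1=C/CO[C@@]2(C)CC[C@@H]3[C@@]4(C)CCCC(C)(C)[C@@H]4[C@@H](O[Si](C)(C)C(C)(C)C)C[C@@]3(C)[C@@H]2CC1 | intermediate
21 | CNP0179324.1: 6α-hydroxy tricycle with the 13α-O–C19 oxocene, ring-cis (Z) C17=C18 | C/C1=C/CO[C@@]2(C)CC[C@@H]3[C@@]4(C)CCCC(C)(C)[C@@H]4[C@@H](O)C[C@@]3(C)[C@@H]2CC1 | target

**Totals and risks**

Total step count: 13. Longest linear sequence: 13 steps (1 to 21).

Most likely to fail, step 8: the seven-membered mixed acetal may fail to close or may reopen to the acyclic enol ether, and warm acid may dehydrate the tertiary alcohol. The fallback closes the oxepine by metathesis instead of acetal chemistry and sets out from 13. Iridium-catalysed transfer vinylation ([Ir(cod)Cl]2, Na2CO3, vinyl acetate, toluene, 100 °C) should give the O-vinyl ketone F1. Wittig methylenation (Ph3PCH3Br, KOtBu, THF, 0 °C) should give the vinyl ether with isopropenyl terminus F2. Ring-closing metathesis with the second-generation Grubbs catalyst (toluene, 80 °C) then forms the O–C19H=C17 bond and comes back to the route at 16.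

Second, step 10: the oxocarbenium ion may lose a proton from C16 to give a dienol ether, acetate may be captured at C17, or the cyclopropane may open uncontrolled already during step 9. The fallback gives up ring expansion for direct ring closure and sets out from 13. Wittig methylenation (Ph3PCH3Br, KOtBu, THF) should give the isopropenyl tertiary alcohol F3, and O-allylation (KH, allyl bromide, THF, 0 °C to rt) the allyl ether F4. Ring-closing metathesis with the second-generation Hoveyda–Grubbs catalyst (toluene, 80 °C, high dilution) should close the oxocene, whose ring olefin can only be cis, and comes back to the route at 20.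

Third, step 6: the silyl ether may be cleaved by the acid, or protonation of the exocyclic methylene may be too slow with this acid to outrun side reactions. The fallback changes the protecting-group logic and sets out from 11. TBAF (THF, rt) should give the free 6α-alcohol dienone F5. Cyclization in FSO3H/2-nitropropane at −78 °C, followed by aqueous acid, should give the diol ketone F6. Selective silylation of the secondary 6α-OH (TBSOTf, 1 equiv, 2,6-lutidine, CH2Cl2, −78 °C) comes back to the route at 13.

Further compounds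
F1 | step 8 | O-vinyl ether of hydroxy ketone 13 (13α-OCH=CH2, 14β-(3-oxobutyl)) | C=CO[C@@]1(C)CC[C@@H]2[C@@]3(C)CCCC(C)(C)[C@@H]3[C@@H](O[Si](C)(C)C(C)(C)C)C[C@@]2(C)[C@@H]1CCC(C)=O
F2 | step 8 | 13α-vinyl ether with 14β-CH2CH2C(CH3)=CH2 | C=CO[C@@]1(C)CC[C@@H]2[C@@]3(C)CCCC(C)(C)[C@@H]3[C@@H](O[Si](C)(C)C(C)(C)C)C[C@@]2(C)[C@@H]1CCC(C)=C
F3 | step 10 | 13α-hydroxy compound with 14β-CH2CH2C(CH3)=CH2 | O[C@@]1(C)CC[C@@H]2[C@@]3(C)CCCC(C)(C)[C@@H]3[C@@H](O[Si](C)(C)C(C)(C)C)C[C@@]2(C)[C@@H]1CCC(C)=C
F4 | step 10 | 13α-allyl ether with 14β-CH2CH2C(CH3)=CH2 | C=CCO[C@@]1(C)CC[C@@H]2[C@@]3(C)CCCC(C)(C)[C@@H]3[C@@H](O[Si](C)(C)C(C)(C)C)C[C@@]2(C)[C@@H]1CCC(C)=C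
F5 | step 6 | (13E)-dienone with free 6α-OH | CC(=O)CC/C=C(\C)CC[C@H]1C(=C)C[C@H](O)[C@H]2C(C)(C)CCC[C@]12C
F6 | step 6 | tricyclic 6α,13α-diol ketone, 14β-(3-oxobutyl) | O[C@@]1(C)CC[C@@H]2[C@@]3(C)CCCC(C)(C)[C@@H]3[C@@H](O)C[C@@]2(C)[C@@H]1CCC(C)=O
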